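The benzoate ring of gentiside A is substituted only at C1 (ester), C2 and C3 (hydroxyls); C4, C5 and C6 carry hydrogen alone. The ring is therefore cut at C4=C5. An acyclic β-keto ester of 20-methylhenicosan-1-ol, bearing an allyl group at the future C1 and a vinyl group at the benzyloxy-substituted future C3, is closed by ring-closing olefin metathesis. This single operation builds the six-membered carbocycle with the ester and both oxygens in place, one dehydrogenation below the arene. Selenoxide elimination then aromatises, and hydrogenolysis frees the catechol. The iso-branched alcohol is made from pentadecanolide and 1-bromo-5-methylhexane by copper-catalysed coupling.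

Key step: step 9

Remark: the target is achiral; 7 is used as the racemate, and every stereocentre on the way (in 8, 9 and 11–18) is carried as a mixture and erased at aromatisation, so no SMILES carries a stereodescriptor. Alkoxide, carboxylate and enolate salts of numbered compounds that exist only until work-up are not numbered separately.

Step 1
Reactants: 1 pentadecanolide (oxacyclohexadecan-2-one)
Product: 2 pentadecane-1,15-diol
Conditions: LiAlH4 (1.2 equiv), THF, 0 °C → reflux; aqueous NaOH work-up
Reagents that add atoms: none
Why: Hydride reduction of a lactone to the diol with LiAlH4 is a standard ester reduction, and the saturated chain offers no competing site.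

Step 2
Reactants: 2 pentadecane-1,15-diol
Product: 3 15-bromopentadecan-1-ol
Conditions: 48% aq. HBr (1.2 equiv), toluene, reflux
Reagents that add atoms: hydrogen bromide, Br
Why: SN2 displacement of one protonated hydroxyl by bromide; in the two-phase toluene/aqueous HBr system an α,ω-diol is known to stop largely at the bromo alcohol, which resists a second substitution.

Step 3
Reactants: 3 15-bromopentadecan-1-ol; 4 1-bromo-5-methylhexane
Product: 6 20-methylhenicosan-1-ol, via (5-methylhexyl)magnesium bromide 5 (not isolated)
Conditions: 4, Mg turnings, THF, 45 °C; then 3 (0.4 equiv relative to 5), Li2CuCl4 (3 mol%), THF, −20 °C → rt; NH4Cl aq.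
Reagents that add atoms: none
Why: Copper-catalysed alkyl–alkyl cross-coupling of a primary Grignard reagent with a primary bromide (Kochi coupling); the first equivalent of 5 turns the hydroxyl into an inert magnesium alkoxide, and the 7 + 15 carbon count gives the iso-C22 chain directly at the alkane oxidation level.

Step 4
Reactants: 7 methyl 2-hydroxybut-3-enoate (racemic)
Product: 8 methyl 2-(benzyloxy)but-3-enoate (racemic)
Conditions: benzyl 2,2,2-trichloroacetimidate (1.3 equiv), TfOH (5 mol%), CH2Cl2/cyclohexane, 0 °C → rt
Reagents that add atoms: benzyl 2,2,2-trichloroacetimidate, N=C(OCc1ccccc1)C(Cl)(Cl)Cl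
Why: Acid-catalysed O-benzylation with the trichloroacetimidate avoids any base, so the doubly activated α-hydrogen is not removed and the β,γ-double bond should not move into conjugation.

Step 5
Reactants: 8 methyl 2-(benzyloxy)but-3-enoate
Product: 9 2-(benzyloxy)but-3-enoic acid (racemic)
Conditions: LiOH·H2O (1.5 equiv), THF/H2O 3:1, 0 °C; then 1 M HCl to pH 2–3
Reagents that add atoms: lithium hydroxide, [Li+].[OH-]
Why: Saponification of an α-alkoxy methyl ester is fast at 0 °C, and the carboxylate formed is no longer prone to α-deprotonation, which protects the position of the alkene.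

Step 6
Reactants: 9 2-(benzyloxy)but-3-enoic acid; 10 Meldrum's acid (2,2-dimethyl-1,3-dioxane-4,6-dione)
Product: 11 5-[2-(benzyloxy)-1-hydroxybut-3-en-1-ylidene]-2,2-dimethyl-1,3-dioxane-4,6-dione (acyl Meldrum's acid, enol form, racemic)
Conditions: DCC (1.1 equiv), DMAP (1.5 equiv), CH2Cl2, 0 °C → rt; filter; cold 5% KHSO4 wash; used crude
Reagents that add atoms: none
Why: Carbodiimide-mediated C-acylation of Meldrum's acid under DMAP catalysis is general for α-alkoxy acids and should give the enolised acyl Meldrum's acid.

Step 7
Reactants: 11 acyl Meldrum's acid (1.2 equiv); 6 20-methylhenicosan-1-ol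
Product: 13 20-methylhenicosyl 4-(benzyloxy)-3-oxohex-5-enoate (racemic), via acylketene 12 (not isolated)
Conditions: toluene, 90 °C
Reagents that add atoms: none
Why: Thermal retro-[4+2] fragmentation of the acyl Meldrum's acid expels acetone and CO2 to give an acylketene, which the primary alcohol traps as the β-keto ester under neutral conditions that do not endanger the vinyl group.

Step 8
Reactants: 13 20-methylhenicosyl 4-(benzyloxy)-3-oxohex-5-enoate
Product: 14 20-methylhenicosyl 2-allyl-4-(benzyloxy)-3-oxohex-5-enoate (mixture of diastereomers)
Conditions: NaH (0.95 equiv), THF, 0 °C; allyl bromide (1.05 equiv), 0 °C → rt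
Reagents that add atoms: allyl bromide, C=CCBr
Why: SN2 C-alkylation of the sodium enolate of a β-keto ester with allyl bromide; substoichiometric base deprotonates only C2, which limits double allylation and leaves the C4–H alone, and the new C2 stereocentre is formed without control because it is erased later.

Step 9
Reactants: 14 20-methylhenicosyl 2-allyl-4-(benzyloxy)-3-oxohex-5-enoate
Product: 15 20-methylhenicosyl 3-(benzyloxy)-2-oxocyclohex-4-ene-1-carboxylate (mixture of diastereomers)
Conditions: second-generation Grubbs catalyst (1,3-dimesitylimidazolidin-2-ylidene)(PCy3)Cl2Ru=CHPh (5 mol%), 1,4-benzoquinone (10 mol%), CH2Cl2 (0.005 M), 40 °C, argon sparge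
Reagents that add atoms: none
Why: The ruthenium benzylidene exchanges onto the unhindered terminal alkene of the allyl group; the resulting alkylidene adds [2+2] to the vinyl group on the benzyloxy-bearing carbon, and cycloreversion of the ruthenacyclobutane releases the cyclohexene while the two terminal CH2 units leave as ethylene. The closest known reaction type is ring-closing metathesis of 1,7-dienes to cyclohexenes carrying ketone and ester groups that are later aromatised to phenols. The single ring closes by intramolecular olefin metathesis of a 1,7-diene, giving a six-membered carbocycle with an endocyclic cis C4=C5 alkene (benzoate numbering). No stereocentre is created; the two existing ones (C1 and C3) are carried as a mixture, both diastereomers can close because the tether runs through the sp2 ketone carbon, and both centres disappear at aromatisation. The step needs ring closure to beat intermolecular metathesis and double-bond migration: high dilution, the ease of six-ring formation from two monosubstituted alkenes, removal of ethylene and benzoquinone as a scavenger of ruthenium hydride should secure this. The benzyl ether is a poor leaving group, so the C3 oxygen should be retained.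

Step 10
Reactants: 15 20-methylhenicosyl 3-(benzyloxy)-2-oxocyclohex-4-ene-1-carboxylate
Product: 19 20-methylhenicosyl 3-(benzyloxy)-2-hydroxybenzoate, via α-phenylselanyl keto ester 16 (not isolated), via selenoxide 17 (not isolated), via dienone tautomer 18 (not isolated)
Conditions: NaH (1.05 equiv), THF, 0 °C; PhSeCl (1.1 equiv), −78 → 0 °C; then H2O2 (30% aq., 3 equiv), 0 °C → rt
Reagents that add atoms: none
Why: α-Selenenylation of the β-keto ester enolate at C1, oxidation to the selenoxide and syn-elimination, which can only take a C6 hydrogen, install C1=C6; the resulting cyclohexa-2,4-dienone tautomerises to the phenol and all stereocentres vanish.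

Step 11
Reactants: 19 20-methylhenicosyl 3-(benzyloxy)-2-hydroxybenzoate
Product: 20 gentiside A (20-methylhenicosyl 2,3-dihydroxybenzoate)
Conditions: H2 (1 atm), Pd/C (10% Pd on carbon), EtOAc/THF, rt
Reagents that add atoms: none
Why: Hydrogenolysis of an aryl benzyl ether over Pd/C is fast under 1 atm of hydrogen and should leave the alkyl ester and the arene intact, as no alkene remains to be reduced.

Compound list
1 | pentadecanolide (oxacyclohexadecan-2-one) | O=C1CCCCCCCCCCCCCCO1 | starting material
2 | pentadecane-1,15-diol | OCCCCCCCCCCCCCCCO | intermediate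
3 | 15-bromopentadecan-1-ol | OCCCCCCCCCCCCCCCBr | intermediate
4 | 1-bromo-5-methylhexane | CC(C)CCCCBr | starting material
5 | (5-methylhexyl)magnesium bromide | CC(C)CCCC[Mg]Br | intermediate (not isolated)
6 | 20-methylhenicosan-1-ol | CC(C)CCCCCCCCCCCCCCCCCCCO | intermediate
7 | methyl 2-hydroxybut-3-enoate (racemic) | COC(=O)C(O)C=C | starting material
8 | methyl 2-(benzyloxy)but-3-enoate (racemic) | COC(=O)C(OCc1ccccc1)C=C | intermediate
9 | 2-(benzyloxy)but-3-enoic acid (racemic) | OC(=O)C(OCc1ccccc1)C=C | intermediate
10 | Meldrum's acid (2,2-dimethyl-1,3-dioxane-4,6-dione) | CC1(C)OC(=O)CC(=O)O1 | starting material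
11 | 5-[2-(benzyloxy)-1-hydroxybut-3-en-1-ylidene]-2,2-dimethyl-1,3-dioxane-4,6-dione (racemic, enol form) | CC1(C)OC(=O)C(=C(O)C(OCc2ccccc2)C=C)C(=O)O1 | intermediate
12 | 4-(benzyloxy)hexa-1,5-diene-1,3-dione (acylketene, racemic) | O=C=CC(=O)C(OCc1ccccc1)C=C | intermediate (not isolated)
13 | 20-methylhenicosyl 4-(benzyloxy)-3-oxohex-5-enoate (racemic) | CC(C)CCCCCCCCCCCCCCCCCCCOC(=O)CC(=O)C(OCc1ccccc1)C=C | intermediate
14 | 20-methylhenicosyl 2-allyl-4-(benzyloxy)-3-oxohex-5-enoate (mixture of diastereomers) | CC(C)CCCCCCCCCCCCCCCCCCCOC(=O)C(CC=C)C(=O)C(OCc1ccccc1)C=C | intermediate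
15 | 20-methylhenicosyl 3-(benzyloxy)-2-oxocyclohex-4-ene-1-carboxylate (mixture of diastereomers) | CC(C)CCCCCCCCCCCCCCCCCCCOC(=O)C1CC=CC(OCc2ccccc2)C1=O | intermediate
16 | 20-methylhenicosyl 3-(benzyloxy)-2-oxo-1-(phenylselanyl)cyclohex-4-ene-1-carboxylate (mixture of diastereomers) | CC(C)CCCCCCCCCCCCCCCCCCCOC(=O)C1([Se]c2ccccc2)CC=CC(OCc2ccccc2)C1=O | intermediate (not isolated)
17 | 20-methylhenicosyl 3-(benzyloxy)-2-oxo-1-(phenylseleninyl)cyclohex-4-ene-1-carboxylate (mixture of diastereomers) | CC(C)CCCCCCCCCCCCCCCCCCCOC(=O)C1([Se](=O)c2ccccc2)CC=CC(OCc2ccccc2)C1=O | intermediate (not isolated)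
18 | 20-methylhenicosyl 5-(benzyloxy)-6-oxocyclohexa-1,3-diene-1-carboxylate (racemic) | CC(C)CCCCCCCCCCCCCCCCCCCOC(=O)C1=CC=CC(OCc2ccccc2)C1=O | intermediate (not isolated)
19 | 20-methylhenicosyl 3-(benzyloxy)-2-hydroxybenzoate | CC(C)CCCCCCCCCCCCCCCCCCCOC(=O)c1cccc(OCc2ccccc2)c1O | intermediate
20 | gentiside A (20-methylhenicosyl 2,3-dihydroxybenzoate) | CC(C)CCCCCCCCCCCCCCCCCCCOC(=O)c1cccc(O)c1O | target

Total step count: 11.
Longest linear sequence: 8 steps (7 → 20 through steps 4–11; equally 1 → 20 through steps 1–3 and 7–11).

Steps most likely to fail

1. Step 9 (ring-closing metathesis). The enolisable 1,3-dicarbonyl unit may chelate ruthenium and stall turnover. Ruthenium hydride formed by catalyst decay may also move the allyl or vinyl double bond along the chain before closure, leading to oligomers, a ring-contracted product or a conjugated enone that cannot close. The fallback sets out from 14 and comes back at 15. The ketone of 14 is reduced with NaBH4 (MeOH/THF, −20 °C) to the β-hydroxy ester 20-methylhenicosyl 2-allyl-4-(benzyloxy)-3-hydroxyhex-5-enoate F1, a diene that neither chelates nor enolises. Ring-closing metathesis of F1 with the same ruthenium catalyst should give 20-methylhenicosyl 3-(benzyloxy)-2-hydroxycyclohex-4-ene-1-carboxylate F2. Oxidation of F2 with Dess–Martin periodinane (CH2Cl2, NaHCO3) returns the route to 15.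

2. Step 10 (aromatisation). Electrophilic selenium may add across the C4=C5 alkene instead of substituting at C1, or the peroxide and the seleninic acid may over-oxidise the electron-rich phenol once it has formed. The fallback sets out from 15 and comes back at 19. It is a direct dehydrogenation with DDQ (1.1 equiv, toluene, rt → 60 °C). The enol tautomer of 15 is a cyclohexa-1,4-diene, from which DDQ should abstract hydride at the doubly allylic C6; loss of the C3 proton then gives 19. No new compound arises (F0).

3. Step 6 (acylation of Meldrum's acid). DMAP may deprotonate the activated acyl species at the α-carbon (ketene or dienolate formation), which moves the double bond into conjugation with the carbonyl group; the acidic product may also decompose on work-up. The fallback sets out from 6, 9 and 10 and comes back at 13, bypassing 11 and 12. Alcohol 6 is heated with 10 in toluene to give the malonic half-ester 3-[(20-methylhenicosyl)oxy]-3-oxopropanoic acid F3. Acid 9 is activated with 1,1'-carbonyldiimidazole (THF, rt) to the acyl imidazolide 2-(benzyloxy)-1-(1H-imidazol-1-yl)but-3-en-1-one F4. The magnesium salt of F3 (MgCl2, Et3N, THF) is acylated by F4 and decarboxylates in a Masamune–Brooks-type decarboxylative Claisen condensation to give 13.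

Further compounds
F1 | step 9 | 20-methylhenicosyl 2-allyl-4-(benzyloxy)-3-hydroxyhex-5-enoate (mixture of diastereomers) | CC(C)CCCCCCCCCCCCCCCCCCCOC(=O)C(CC=C)C(O)C(OCc1ccccc1)C=C
F2 | step 9 | 20-methylhenicosyl 3-(benzyloxy)-2-hydroxycyclohex-4-ene-1-carboxylate (mixture of diastereomers) | CC(C)CCCCCCCCCCCCCCCCCCCOC(=O)C1CC=CC(OCc2ccccc2)C1O
F0 | step 10 | none | none
F3 | step 6 | 3-[(20-methylhenicosyl)oxy]-3-oxopropanoic acid | CC(C)CCCCCCCCCCCCCCCCCCCOC(=O)CC(=O)O
F4 | step 6 | 2-(benzyloxy)-1-(1H-imidazol-1-yl)but-3-en-1-one (racemic) | C=CC(OCc1ccccc1)C(=O)n1ccnc1
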